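The route cuts the C4–C5 bond of the heptanoid chain. The C3 ketone and the C5 carbinol are a 1,3-related aldol pair, so this cut gives a ring A (guaiacyl) methyl ketone and a ring B (syringyl) 3-arylpropanal of similar size. A reagent-controlled boron aldol then joins the halves and sets the single stereocentre (5R) in one operation, with no substrate bias to overcome. The aldol partners are O-benzylzingerone and 3-(4-benzyloxy-3,5-dimethoxyphenyl)propanal; both phenols are masked as benzyl ethers so that one neutral hydrogenolysis ends the synthesis.

Key step: step 5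

Assumption (facial sense): (+)-Ipc2BCl, the reagent made from (−)-α-pinene, is taken to deliver a methyl ketone enolate to the Si face of an unbranched aldehyde, which gives 5R here. If Mosher ester analysis of the first run shows the opposite sense, (−)-Ipc2BCl is used with no other change.

Structure check: C5 is R in the target and in the protected aldol (priorities OH > C4 > C6 > H); no structure needed correction.

Remark (ring B source): the aldehyde is made from commercial 4-allyl-2,6-dimethoxyphenol, which already carries the three-carbon chain. This takes three robust steps and avoids a partial ester reduction.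

Step 1
Reactants: 1 zingerone; 2 benzyl bromide
Product: 3 4-[4-(benzyloxy)-3-methoxyphenyl]butan-2-one (O-benzylzingerone)
Conditions: K2CO3, DMF, rt
Reagents that add atoms: none
Why: Williamson ether synthesis, in which K2CO3 forms the phenoxide but is too weak to enolise the methyl ketone, so O-benzylation should be the only pathway.

Step 2
Reactants: 4 4-allyl-2,6-dimethoxyphenol (methoxyeugenol); 2 benzyl bromide
Product: 5 5-allyl-2-(benzyloxy)-1,3-dimethoxybenzene
Conditions: K2CO3, DMF, 60 °C
Reagents that add atoms: none
Why: Williamson ether synthesis, in which the hindered 2,6-dimethoxyphenoxide still reacts with the reactive benzylic bromide and carbonate is too weak a base to move the allyl double bond into conjugation.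

Step 3
Reactants: 5 5-allyl-2-(benzyloxy)-1,3-dimethoxybenzene
Product: 7 3-[4-(benzyloxy)-3,5-dimethoxyphenyl]propan-1-ol, via primary alkylborane 6 (not isolated)
Conditions: 9-BBN, THF, 0 °C to rt; then NaOH aq, H2O2, 0 °C to rt
Reagents that add atoms: hydrogen peroxide, OO
Why: Brown hydroboration–oxidation, in which the bulky 9-BBN places boron on the terminal carbon of the monosubstituted alkene and alkaline peroxide turns the C–B bond into C–OH, leaving the benzyl ether and the arene untouched.

Step 4
Reactants: 7 3-[4-(benzyloxy)-3,5-dimethoxyphenyl]propan-1-ol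
Product: 8 3-[4-(benzyloxy)-3,5-dimethoxyphenyl]propanal
Conditions: Dess–Martin periodinane, CH2Cl2, 0 °C to rt
Reagents that add atoms: none
Why: Dess–Martin oxidation, which under anhydrous conditions should stop at the aldehyde and tolerates the electron-rich ring and the benzyl ether; the aldehyde is used promptly.

Step 5
Reactants: 3 4-[4-(benzyloxy)-3-methoxyphenyl]butan-2-one; 8 3-[4-(benzyloxy)-3,5-dimethoxyphenyl]propanal
Product: 11 (5R)-1-[4-(benzyloxy)-3-methoxyphenyl]-7-[4-(benzyloxy)-3,5-dimethoxyphenyl]-5-hydroxyheptan-3-one, via enol borinate 9 (not isolated), via boron aldolate 10 (not isolated)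
Conditions: (+)-Ipc2BCl, Et3N, Et2O, 0 °C; then 8, −78 to −20 °C; then H2O2, MeOH, pH 7 buffer, 0 °C
Reagents that add atoms: none
Why: Ipc2BCl binds the ketone oxygen and Et3N removes a proton from the unhindered methyl group to give enol borinate 9; the aldehyde then binds boron and the C4–C5 bond forms through a closed six-membered boron-bridged transition state to give aldolate 10, which peroxide releases as 11. The closest known reaction type is the asymmetric boron aldol of methyl ketones with aldehydes after Ipc2BCl/tertiary amine enolisation. No ring is closed, so no mode of closure applies. The one new stereocentre, C5, is controlled by the isopinocampheyl ligands alone, which are expected to send the enolate to the Si face of the aldehyde and so give 5R; neither partner has a stereocentre or an α-branch that could oppose the reagent. The step needs enolisation at the methyl group and not at the C2 methylene, secured by the bulk of the dialkylboron chloride under kinetic conditions, and cross-aldol over self-aldol, secured by forming 9 completely before the enolisable aldehyde is added cold. The buffered oxidative work-up cleaves the B–O and B–C bonds without exposing the β-hydroxy ketone to acid or base, which guards against dehydration and retro-aldol.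

Step 6
Reactants: 11 (5R)-1-[4-(benzyloxy)-3-methoxyphenyl]-7-[4-(benzyloxy)-3,5-dimethoxyphenyl]-5-hydroxyheptan-3-one
Product: 12 (5R)-5-hydroxy-7-(4-hydroxy-3,5-dimethoxyphenyl)-1-(4-hydroxy-3-methoxyphenyl)heptan-3-one
Conditions: H2 (1 atm), 10% Pd/C, EtOAc–EtOH, rt
Reagents that add atoms: none
Why: Catalytic hydrogenolysis of the two aryl benzyl ethers, which should cleave only the benzylic C–O bonds, since the non-benzylic ketone and the C5 alcohol are inert at 1 atm and rt and the neutral medium gives no path to β-elimination or retro-aldol, so C5 stays R.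

Compound list
1 | zingerone, 4-(4-hydroxy-3-methoxyphenyl)butan-2-one | COc1cc(CCC(C)=O)ccc1O | starting material
2 | benzyl bromide | BrCc1ccccc1 | starting material
3 | 4-[4-(benzyloxy)-3-methoxyphenyl]butan-2-one (O-benzylzingerone) | COc1cc(CCC(C)=O)ccc1OCc1ccccc1 | intermediate
4 | 4-allyl-2,6-dimethoxyphenol (methoxyeugenol) | C=CCc1cc(OC)c(O)c(OC)c1 | starting material
5 | 5-allyl-2-(benzyloxy)-1,3-dimethoxybenzene | C=CCc1cc(OC)c(OCc2ccccc2)c(OC)c1 | intermediate
6 | 9-{3-[4-(benzyloxy)-3,5-dimethoxyphenyl]propyl}-9-borabicyclo[3.3.1]nonane | COc1cc(CCCB2C3CCCC2CCC3)cc(OC)c1OCc1ccccc1 | intermediate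
7 | 3-[4-(benzyloxy)-3,5-dimethoxyphenyl]propan-1-ol | OCCCc1cc(OC)c(OCc2ccccc2)c(OC)c1 | intermediate
8 | 3-[4-(benzyloxy)-3,5-dimethoxyphenyl]propanal | O=CCCc1cc(OC)c(OCc2ccccc2)c(OC)c1 | intermediate
9 | 4-[4-(benzyloxy)-3-methoxyphenyl]but-1-en-2-yl bis[(1S,2R,3S,5S)-2,6,6-trimethylbicyclo[3.1.1]hept-3-yl]borinate (enol borinate of 3; isopinocampheyl groups from (−)-α-pinene) | C=C(CCc1ccc(OCc2ccccc2)c(OC)c1)OB([C@H]1C[C@H]2C[C@H](C2(C)C)[C@@H]1C)[C@H]1C[C@H]2C[C@H](C2(C)C)[C@@H]1C | intermediate
10 | (5R)-boron aldolate: 11 with its C5 oxygen bound to a bis[(1S,2R,3S,5S)-isopinocampheyl]boryl group | COc1cc(CCC(=O)C[C@H](OB([C@H]3C[C@H]4C[C@H](C4(C)C)[C@@H]3C)[C@H]3C[C@H]4C[C@H](C4(C)C)[C@@H]3C)CCc2cc(OC)c(OCc3ccccc3)c(OC)c2)ccc1OCc1ccccc1 | intermediate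
11 | (5R)-1-[4-(benzyloxy)-3-methoxyphenyl]-7-[4-(benzyloxy)-3,5-dimethoxyphenyl]-5-hydroxyheptan-3-one | COc1cc(CCC(=O)C[C@H](O)CCc2cc(OC)c(OCc3ccccc3)c(OC)c2)ccc1OCc1ccccc1 | intermediate
12 | (5R)-5-hydroxy-7-(4-hydroxy-3,5-dimethoxyphenyl)-1-(4-hydroxy-3-methoxyphenyl)heptan-3-one | COc1cc(CCC(=O)C[C@H](O)CCc2cc(OC)c(O)c(OC)c2)ccc1O | target

Total step count: 6. Longest linear sequence: 5 steps (4 → 5 → 7 → 8 → 11 → 12).

Steps most likely to fail

1. Step 5. The isopinocampheyl groups may tell the two aldehyde faces apart only moderately, as is usual for methyl ketone enol borinates, and some enolisation toward the C2 methylene would lower the yield. Enantiomeric purity would be measured on 11 by chiral HPLC, and recrystallisation of 11 would be tried first if it is a solid. The fallback replaces the closed boron transition state by an open, catalyst-controlled Mukaiyama aldol. It sets out from 3: kinetic deprotonation with LiN(iPr)2 in THF at −78 °C and trapping with Me3SiCl should give the terminal enol silane 1-(benzyloxy)-2-methoxy-4-[3-(trimethylsilyloxy)but-3-en-1-yl]benzene F1. Addition of this enol silane to 8 in EtCN at −78 °C, under the B-butyl oxazaborolidinone made from N-tosyl-D-tryptophan and BuB(OH)2, should give (5R)-1-[4-(benzyloxy)-3-methoxyphenyl]-7-[4-(benzyloxy)-3,5-dimethoxyphenyl]-5-(trimethylsilyloxy)heptan-3-one F2. This catalyst antipode is the one expected to leave the Si face open; the sense would be checked as above. Brief treatment with dilute aqueous HCl in THF at 0 °C should remove the silyl group and return to the route at 11.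

2. Step 6. Acid traces on the catalyst could trigger β-elimination of the C5 hydroxyl followed by hydrogenation of the enone, which would erase the stereocentre; cleavage of the hindered ring B benzyl ether could also stall. The fallback abandons reductive cleavage for Lewis-acid dealkylation. It sets out from 11: BCl3 with pentamethylbenzene as cation trap in CH2Cl2 at −78 °C, then a MeOH and aqueous NaHCO3 quench. The β-hydroxy ketone is held as a boron chelate at this temperature and the aryl methyl ethers should survive. It returns to the route at 12 and makes no new compound (F0).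

3. Step 4. The enolisable aldehyde could be over-oxidised or could self-condense during oxidation and isolation. The fallback reaches the aldehyde by reduction from a stable, storable amide. It sets out from 7: TEMPO (catalytic) and PhI(OAc)2 in MeCN–water should oxidise it through to 3-[4-(benzyloxy)-3,5-dimethoxyphenyl]propanoic acid F3. Activation with 1,1'-carbonyldiimidazole and reaction with MeNHOMe·HCl in CH2Cl2 should give 3-[4-(benzyloxy)-3,5-dimethoxyphenyl]-N-methoxy-N-methylpropanamide F4. Reduction with LiAlH4 in THF at −40 to 0 °C forms a stable chelated adduct that releases the aldehyde only on cold aqueous KHSO4 quench, returning to the route at 8, which is taken directly into step 5.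

Further compounds
F1 | step 5 | 1-(benzyloxy)-2-methoxy-4-[3-(trimethylsilyloxy)but-3-en-1-yl]benzene | C=C(CCc1ccc(OCc2ccccc2)c(OC)c1)O[Si](C)(C)C
F2 | step 5 | (5R)-1-[4-(benzyloxy)-3-methoxyphenyl]-7-[4-(benzyloxy)-3,5-dimethoxyphenyl]-5-(trimethylsilyloxy)heptan-3-one | COc1cc(CCC(=O)C[C@H](O[Si](C)(C)C)CCc2cc(OC)c(OCc3ccccc3)c(OC)c2)ccc1OCc1ccccc1
F0 | step 6 | none | none
F3 | step 4 | 3-[4-(benzyloxy)-3,5-dimethoxyphenyl]propanoic acid | OC(=O)CCc1cc(OC)c(OCc2ccccc2)c(OC)c1
F4 | step 4 | 3-[4-(benzyloxy)-3,5-dimethoxyphenyl]-N-methoxy-N-methylpropanamide | CON(C)C(=O)CCc1cc(OC)c(OCc2ccccc2)c(OC)c1
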